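## Retrosynthetic overview

1. The plan rests on ring A, the 1,2-dioxane O–O–C3–C4–C5–C6 (chain numbered C1–C9 from the carboxyl carbon): its two C–O bonds sit at the ends of the four-carbon unit C3–C6 and the C3 side chain is cis to the C6 methyl, which is what O2 leaves when it adds to both termini of a 1,3-diene.
2. Key disconnection: both C–O bonds of ring A, by suprafacial [4+2] addition of singlet oxygen to the (3E,5Z)-diene C3=C4–C5=C6 carrying C1 as a TBS ether and C9 as a methyl ester. Ring A is the only ring made in the route and is closed first, on the open chain.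
3. Diene: Julia–Kocienski olefination (C3=C4) of a (Z)-enal ester cut out of neryl acetate (C4–C9, Z-alkene bought) with a 1-phenyltetrazolyl sulfone from methyl (R)-3-hydroxy-2-methylpropanoate (C1–C3, C2 bought).
4. After the peroxide: diimide saturates C4=C5; the C9 acid chloride is joined by Stille acylation to the dienylstannane of the carbobicycle (rings B and C, already present in 6-methoxy-1-tetralone); tosylhydrazone reduction with 1,3-alkene transposition sets the (Z)-C9=C2′ alkene.
5. End: C1 desilylation and oxidation to the acid. The electron-rich alkenes of the bicycle are brought in only after the photooxygenation, so singlet oxygen meets the diene alone.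

Key step: step 12

Assumption: neryl acetate, the commercial acetate of nerol, is used as starting material, and the two cis-dioxine diastereomers from step 12 are assumed separable by chromatography.
Numbering used below: chain atoms C1–C9 from the acid carbon of the target; ring atoms of the carbobicycle carry primed naphthalene locants (C2′ is the alkylidene carbon, C5′ the gem-dimethyl carbon).

## Route

**Fragment 1: the (Z)-enal ester (C4–C9)**

Step 1
Reactants: 1 neryl acetate
Product: 2 (2Z)-5-(3,3-dimethyloxiran-2-yl)-3-methylpent-2-en-1-yl acetate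
Conditions: mCPBA (1.05 equiv), NaHCO3, CH2Cl2, 0 °C
Reagents that add atoms: 3-chloroperoxybenzoic acid, OOC(=O)c1cccc(Cl)c1
Why: Prilezhaev epoxidation is electrophilic, so the peracid should take the remote trisubstituted alkene and leave the 2,3-alkene, which is deactivated by the allylic acetate.

Step 2
Reactants: 2 (2Z)-5-(3,3-dimethyloxiran-2-yl)-3-methylpent-2-en-1-yl acetate
Product: 4 (2Z)-3-methyl-6-oxohex-2-en-1-yl acetate, via vicinal diol 3 (not isolated)
Conditions: H5IO6, THF/H2O, 0 °C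
Reagents that add atoms: none
Why: Periodic acid opens the epoxide with water at the tertiary carbon and cleaves the resulting glycol (Malaprade cleavage), removing the isopropylidene carbon as acetone without touching the allylic acetate or the Z-alkene.

Step 3
Reactants: 4 (2Z)-3-methyl-6-oxohex-2-en-1-yl acetate
Product: 5 (4Z)-6-acetoxy-4-methylhex-4-enoic acid
Conditions: NaClO2, NaH2PO4, 2-methyl-2-butene, t-BuOH/H2O, 0 °C → rt
Reagents that add atoms: sodium chlorite, [Na+].[O-]Cl=O
Why: Pinnick oxidation converts the aldehyde into the acid while the scavenger alkene intercepts hypochlorite, so the trisubstituted alkene and its geometry are preserved.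

Step 4
Reactants: 5 (4Z)-6-acetoxy-4-methylhex-4-enoic acid
Product: 6 methyl (4Z)-6-acetoxy-4-methylhex-4-enoate
Conditions: MeI, K2CO3, DMF, rt
Reagents that add atoms: iodomethane, CI
Why: SN2 O-alkylation of the potassium carboxylate gives the methyl ester under conditions that leave the allylic acetate intact.

Step 5
Reactants: 6 methyl (4Z)-6-acetoxy-4-methylhex-4-enoate
Product: 7 methyl (4Z)-6-hydroxy-4-methylhex-4-enoate
Conditions: K2CO3 (cat.), MeOH, 0 °C
Reagents that add atoms: none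
Why: Carbonate-catalysed transesterification removes the acetate as methyl acetate, while the methyl ester can only exchange with the solvent and is unchanged.

Step 6
Reactants: 7 methyl (4Z)-6-hydroxy-4-methylhex-4-enoate
Product: 8 methyl (4Z)-4-methyl-6-oxohex-4-enoate
Conditions: PhI(OAc)2, TEMPO (cat.), CH2Cl2, rt
Reagents that add atoms: none
Why: Oxoammonium (TEMPO) oxidation of the allylic alcohol stops at the enal and is mild enough to keep the Z-geometry of the β,β-disubstituted enal.

**Fragment 2: the sulfone (C1–C3)**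

Step 7
Reactants: 9 methyl (2R)-3-hydroxy-2-methylpropanoate
Product: 10 methyl (2R)-3-[(tert-butyldimethylsilyl)oxy]-2-methylpropanoate
Conditions: TBSCl, imidazole, DMF, rt
Reagents that add atoms: tert-butyldimethylsilyl chloride, CC(C)(C)[Si](C)(C)Cl
Why: Imidazole-promoted silylation of the primary alcohol proceeds without enolising the ester, so C2 is untouched.

Step 8
Reactants: 10 methyl (2R)-3-[(tert-butyldimethylsilyl)oxy]-2-methylpropanoate
Product: 11 (2S)-3-[(tert-butyldimethylsilyl)oxy]-2-methylpropan-1-ol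
Conditions: DIBAL-H (2.2 equiv), CH2Cl2, −78 → 0 °C
Reagents that add atoms: none
Why: Excess aluminium hydride reduces the ester through the aldehyde to the primary alcohol without epimerising C2 or cleaving the silyl ether (the descriptor changes by priority only).

Step 9
Reactants: 11 (2S)-3-[(tert-butyldimethylsilyl)oxy]-2-methylpropan-1-ol
Product: 12 5-{[(2R)-3-[(tert-butyldimethylsilyl)oxy]-2-methylpropyl]sulfanyl}-1-phenyl-1H-tetrazole
Conditions: 1-phenyl-1H-tetrazole-5-thiol, PPh3, DIAD, THF, 0 °C → rt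
Reagents that add atoms: 1-phenyl-1H-tetrazole-5-thiol, SC1=NN=NN1c1ccccc1
Why: Mitsunobu thioetherification displaces the alkoxyphosphonium ion of the primary alcohol by the acidic thiol in an SN2 step remote from the C2 stereocentre.

Step 10
Reactants: 12 5-{[(2R)-3-[(tert-butyldimethylsilyl)oxy]-2-methylpropyl]sulfanyl}-1-phenyl-1H-tetrazole
Product: 14 5-{[(2R)-3-[(tert-butyldimethylsilyl)oxy]-2-methylpropyl]sulfonyl}-1-phenyl-1H-tetrazole, via sulfoxide 13 (not isolated)
Conditions: (NH4)6Mo7O24·4H2O (cat.), 30% aq. H2O2, EtOH, 0 °C → rt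
Reagents that add atoms: hydrogen peroxide, OO
Why: Peroxomolybdate-catalysed oxidation takes the sulfide through the sulfoxide to the sulfone and leaves the TBS ether untouched.

**Union, key step and peroxide fragment**

Step 11
Reactants: 14 5-{[(2R)-3-[(tert-butyldimethylsilyl)oxy]-2-methylpropyl]sulfonyl}-1-phenyl-1H-tetrazole; 8 methyl (4Z)-4-methyl-6-oxohex-4-enoate
Product: 16 methyl (4Z,6E,8S)-9-[(tert-butyldimethylsilyl)oxy]-4,8-dimethylnona-4,6-dienoate, via potassium sulfonyl carbanion 15 (not isolated)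
Conditions: KN(SiMe3)2, DME, −78 °C; then 8, −78 °C → rt
Reagents that add atoms: none
Why: Julia–Kocienski olefination (addition of the metallated sulfone to the enal, Smiles rearrangement, loss of SO2 and tetrazololate) should give the new C3=C4 bond E-selectively, while pre-metallation at low temperature keeps the Z-enal and the ester from enolisation.

Step 12
Reactants: 16 methyl (4Z,6E,8S)-9-[(tert-butyldimethylsilyl)oxy]-4,8-dimethylnona-4,6-dienoate
Product: 17 methyl 3-[(3S,6R)-6-{(2R)-1-[(tert-butyldimethylsilyl)oxy]propan-2-yl}-3-methyl-3,6-dihydro-1,2-dioxin-3-yl]propanoate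
Conditions: O2, meso-tetraphenylporphyrin (cat.), white LED light, CH2Cl2, −78 °C; chromatographic separation of the two cis-dioxine diastereomers
Reagents that add atoms: dioxygen, O=O
Why: Energy transfer from the triplet sensitiser gives singlet oxygen, which adds across C3 and C6 of the s-cis diene in a suprafacial [4+2] cycloaddition, the hetero-Diels–Alder reaction well known for acyclic 1,3-dienes. Ring A (the 3,6-dihydro-1,2-dioxine) is closed in this single intermolecular event by formation of both C–O bonds, the diene supplying four ring atoms and O2 two. The relative configuration of the two new stereocentres follows from the diene geometry: the C2-bearing group on the E terminus and the methyl on the Z terminus are both outside substituents, so suprafacial addition places them cis. The absolute sense is set by the C2 stereocentre: in the conformer with C2–H eclipsing C3=C4, oxygen should approach anti to the CH2OTBS group, which leads to the desired isomer, but the preference is expected to be modest and the other cis-adduct is removed by chromatography. The step needs periselectivity for [4+2] over the ene and [2+2] modes at the trisubstituted alkene; a non-polar aprotic solvent and low temperature disfavour the polar perepoxide pathways, and the substrate carries no other alkene or oxidisable group.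

Step 13
Reactants: 17 methyl 3-[(3S,6R)-6-{(2R)-1-[(tert-butyldimethylsilyl)oxy]propan-2-yl}-3-methyl-3,6-dihydro-1,2-dioxin-3-yl]propanoate
Product: 18 methyl 3-[(3R,6R)-6-{(2R)-1-[(tert-butyldimethylsilyl)oxy]propan-2-yl}-3-methyl-1,2-dioxan-3-yl]propanoate
Conditions: KO2C–N=N–CO2K, AcOH, MeOH/CH2Cl2, −20 °C → rt
Reagents that add atoms: none
Why: Diimide transfers H2 to the cis-disubstituted ring alkene in a concerted syn fashion without reducing the O–O bond, and the mildly acidic medium avoids Kornblum–DeLaMare cleavage of the allylic peroxide (the descriptor at the quaternary carbon changes by priority only).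

Step 14
Reactants: 18 methyl 3-[(3R,6R)-6-{(2R)-1-[(tert-butyldimethylsilyl)oxy]propan-2-yl}-3-methyl-1,2-dioxan-3-yl]propanoate
Product: 19 3-[(3R,6R)-6-{(2R)-1-[(tert-butyldimethylsilyl)oxy]propan-2-yl}-3-methyl-1,2-dioxan-3-yl]propanoic acid
Conditions: LiOH·H2O, THF/H2O, 0 °C → rt; then 0.5 M HCl to pH 4, 0 °C
Reagents that add atoms: lithium hydroxide, [Li+].[OH-]
Why: Saponification of the unhindered methyl ester should be faster than any base-induced cleavage of the saturated dialkyl peroxide, whose C3–H has no acidifying neighbour, and the primary TBS ether is stable to hydroxide.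

**Fragment 3: the dienylstannane (rings B and C)**

Step 15
Reactants: 20 6-methoxy-1-tetralone
Product: 22 6-methoxy-1,1-dimethyl-1,2,3,4-tetrahydronaphthalene, via tertiary titanium alkoxide 21 (not isolated)
Conditions: Me2Zn, TiCl4 (gives Me2TiCl2), CH2Cl2, −40 → 0 °C
Reagents that add atoms: dimethylzinc, C[Zn]C
Why: Geminal dimethylation with Me2TiCl2 adds methyl to the ketone, the benzylic titanium alkoxide ionises with help from the para-methoxy group, and the cation takes a second methyl from titanium.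

Step 16
Reactants: 22 6-methoxy-1,1-dimethyl-1,2,3,4-tetrahydronaphthalene
Product: 23 6-methoxy-1,1-dimethyl-1,2,3,4,5,8-hexahydronaphthalene
Conditions: Li, NH3(l), THF, t-BuOH, −78 → −33 °C
Reagents that add atoms: none
Why: Birch reduction of the anisole ring protonates ortho and meta to the methoxy group, leaving the enol ether and the tetrasubstituted ring-fusion alkene as an unconjugated 1,4-diene.

Step 17
Reactants: 23 6-methoxy-1,1-dimethyl-1,2,3,4,5,8-hexahydronaphthalene
Product: 24 5,5-dimethyl-3,4,5,6,7,8-hexahydronaphthalen-2(1H)-one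
Conditions: oxalic acid, MeOH/H2O, rt
Reagents that add atoms: water, O
Why: Mild acid hydrolysis of the enol ether releases the ketone, and the weak acid leaves the β,γ-alkene at the ring fusion out of conjugation.

Step 18
Reactants: 24 5,5-dimethyl-3,4,5,6,7,8-hexahydronaphthalen-2(1H)-one
Product: 26 5,5-dimethyl-3,4,5,6,7,8-hexahydronaphthalen-2-yl trifluoromethanesulfonate, via potassium dienolate 25 (not isolated)
Conditions: KN(SiMe3)2, THF, −78 °C; then PhNTf2, −78 → 0 °C
Reagents that add atoms: N-phenylbis(trifluoromethanesulfonimide), O=S(=O)(N(c1ccccc1)S(=O)(=O)C(F)(F)F)C(F)(F)F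
Why: Deprotonation at C1′, the α-position that is also allylic, gives the extended dienolate, and O-sulfonylation fixes the C2′=C1′/C8a′=C4a′ diene.

Step 19
Reactants: 26 5,5-dimethyl-3,4,5,6,7,8-hexahydronaphthalen-2-yl trifluoromethanesulfonate
Product: 27 (5,5-dimethyl-3,4,5,6,7,8-hexahydronaphthalen-2-yl)trimethylstannane
Conditions: (Me3Sn)2, Pd(PPh3)4 (cat.), LiCl, degassed THF, 60 °C
Reagents that add atoms: hexamethylditin, C[Sn](C)(C)[Sn](C)(C)C
Why: Oxidative addition of zerovalent palladium into the alkenyl C–O bond, transmetalation with the distannane and reductive elimination (Stille-type stannylation) give the alkenylstannane with the diene unchanged.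

**Fragment union and end game**

Step 20
Reactants: 19 3-[(3R,6R)-6-{(2R)-1-[(tert-butyldimethylsilyl)oxy]propan-2-yl}-3-methyl-1,2-dioxan-3-yl]propanoic acid; 27 (5,5-dimethyl-3,4,5,6,7,8-hexahydronaphthalen-2-yl)trimethylstannane
Product: 29 1-(5,5-dimethyl-3,4,5,6,7,8-hexahydronaphthalen-2-yl)-3-[(3R,6R)-6-{(2R)-1-[(tert-butyldimethylsilyl)oxy]propan-2-yl}-3-methyl-1,2-dioxan-3-yl]propan-1-one, via acid chloride 28 (not isolated)
Conditions: 1-chloro-N,N,2-trimethylprop-1-en-1-amine, CH2Cl2, 0 °C → rt; then 27, Pd2(dba)3 (cat.), P(2-furyl)3, THF, 45 °C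
Reagents that add atoms: none
Why: The α-chloroenamine makes the acid chloride without releasing HCl (so the TBS ether survives), and Stille acylation then joins the acyl carbon C9 to C2′ with retention of the alkene position, run phosphine-lean and below 50 °C to spare the O–O bond and avoid decarbonylation.

Step 21
Reactants: 29 1-(5,5-dimethyl-3,4,5,6,7,8-hexahydronaphthalen-2-yl)-3-[(3R,6R)-6-{(2R)-1-[(tert-butyldimethylsilyl)oxy]propan-2-yl}-3-methyl-1,2-dioxan-3-yl]propan-1-one
Product: 30 N′-{1-(5,5-dimethyl-3,4,5,6,7,8-hexahydronaphthalen-2-yl)-3-[(3S,6R)-6-{(2R)-1-[(tert-butyldimethylsilyl)oxy]propan-2-yl}-3-methyl-1,2-dioxan-3-yl]propylidene}-4-methylbenzenesulfonohydrazide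
Conditions: TsNHNH2, THF, 4 Å molecular sieves, 40 °C
Reagents that add atoms: 4-methylbenzenesulfonohydrazide, Cc1ccc(cc1)S(=O)(=O)NN
Why: Condensation of the conjugated ketone with the sulfonyl hydrazide under near-neutral dehydrating conditions gives the hydrazone without conjugate addition or loss of the silyl ether (the descriptor at the quaternary carbon changes by priority only).

Step 22
Reactants: 30 N′-{1-(5,5-dimethyl-3,4,5,6,7,8-hexahydronaphthalen-2-yl)-3-[(3S,6R)-6-{(2R)-1-[(tert-butyldimethylsilyl)oxy]propan-2-yl}-3-methyl-1,2-dioxan-3-yl]propylidene}-4-methylbenzenesulfonohydrazide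
Product: 33 tert-butyl{[(2R)-2-{(3R,6S)-6-[(3Z)-3-(5,5-dimethyl-3,4,5,6,7,8-hexahydronaphthalen-2(1H)-ylidene)propyl]-6-methyl-1,2-dioxan-3-yl}propyl]oxy}dimethylsilane, via N-boryl hydrazide 31 (not isolated), via allylic diazene 32 (not isolated)
Conditions: catecholborane, CHCl3, 0 °C; then NaOAc·3H2O, 60 °C
Reagents that add atoms: none
Why: 1,2-Hydroboration of the C=N bond and acetate-induced loss of sulfinate give an allylic diazene whose retro-ene loss of N2 delivers hydrogen to C1′ and moves the alkene to C9=C2′ (tosylhydrazone reduction with 1,3-transposition), and in the early six-membered transition state the C8 chain should avoid A(1,2) strain with the C3′ methylene and so end up cis to C1′, the Z-geometry of the target.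

Step 23
Reactants: 33 tert-butyl{[(2R)-2-{(3R,6S)-6-[(3Z)-3-(5,5-dimethyl-3,4,5,6,7,8-hexahydronaphthalen-2(1H)-ylidene)propyl]-6-methyl-1,2-dioxan-3-yl}propyl]oxy}dimethylsilane
Product: 34 (2R)-2-{(3R,6S)-6-[(3Z)-3-(5,5-dimethyl-3,4,5,6,7,8-hexahydronaphthalen-2(1H)-ylidene)propyl]-6-methyl-1,2-dioxan-3-yl}propan-1-ol
Conditions: HF·pyridine, pyridine, THF, 0 °C → rt
Reagents that add atoms: none
Why: Fluoride cleaves the primary Si–O bond, and the buffered, non-basic, non-reducing medium should spare the peroxide, the skipped diene and C2.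

Step 24
Reactants: 34 (2R)-2-{(3R,6S)-6-[(3Z)-3-(5,5-dimethyl-3,4,5,6,7,8-hexahydronaphthalen-2(1H)-ylidene)propyl]-6-methyl-1,2-dioxan-3-yl}propan-1-ol
Product: 36 (2S)-2-{(3R,6S)-6-[(3Z)-3-(5,5-dimethyl-3,4,5,6,7,8-hexahydronaphthalen-2(1H)-ylidene)propyl]-6-methyl-1,2-dioxan-3-yl}propanoic acid, via aldehyde 35 (not isolated)
Conditions: PhI(OAc)2 (2.2 equiv), TEMPO (cat.), MeCN/H2O, rt
Reagents that add atoms: water, O
Why: Oxoammonium oxidation in aqueous acetonitrile takes the primary alcohol through the aldehyde and its hydrate to the acid under near-neutral conditions that should not epimerise C2, reduce the peroxide or attack the alkenes.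

## Compound list

1 | neryl acetate, (2Z)-3,7-dimethylocta-2,6-dien-1-yl acetate | CC(C)=CCC/C(C)=C\COC(C)=O | starting material
2 | (2Z)-5-(3,3-dimethyloxiran-2-yl)-3-methylpent-2-en-1-yl acetate (racemic epoxide) | CC1(C)OC1CC/C(C)=C\COC(C)=O | intermediate
3 | (2Z)-6,7-dihydroxy-3,7-dimethyloct-2-en-1-yl acetate (not isolated) | CC(C)(O)C(O)CC/C(C)=C\COC(C)=O | intermediate
4 | (2Z)-3-methyl-6-oxohex-2-en-1-yl acetate | O=CCC/C(C)=C\COC(C)=O | intermediate
5 | (4Z)-6-acetoxy-4-methylhex-4-enoic acid | OC(=O)CC/C(C)=C\COC(C)=O | intermediate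
6 | methyl (4Z)-6-acetoxy-4-methylhex-4-enoate | COC(=O)CC/C(C)=C\COC(C)=O | intermediate
7 | methyl (4Z)-6-hydroxy-4-methylhex-4-enoate | COC(=O)CC/C(C)=C\CO | intermediate
8 | methyl (4Z)-4-methyl-6-oxohex-4-enoate | COC(=O)CC/C(C)=C\C=O | intermediate
9 | methyl (2R)-3-hydroxy-2-methylpropanoate | C[C@H](CO)C(=O)OC | starting material
10 | methyl (2R)-3-[(tert-butyldimethylsilyl)oxy]-2-methylpropanoate | C[C@H](CO[Si](C)(C)C(C)(C)C)C(=O)OC | intermediate
11 | (2S)-3-[(tert-butyldimethylsilyl)oxy]-2-methylpropan-1-ol | C[C@H](CO[Si](C)(C)C(C)(C)C)CO | intermediate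
12 | 5-{[(2R)-3-[(tert-butyldimethylsilyl)oxy]-2-methylpropyl]sulfanyl}-1-phenyl-1H-tetrazole | C[C@H](CO[Si](C)(C)C(C)(C)C)CSC1=NN=NN1c1ccccc1 | intermediate
13 | corresponding sulfoxide, mixture at sulfur (not isolated) | C[C@H](CO[Si](C)(C)C(C)(C)C)CS(=O)C1=NN=NN1c1ccccc1 | intermediate
14 | 5-{[(2R)-3-[(tert-butyldimethylsilyl)oxy]-2-methylpropyl]sulfonyl}-1-phenyl-1H-tetrazole | C[C@H](CO[Si](C)(C)C(C)(C)C)CS(=O)(=O)C1=NN=NN1c1ccccc1 | intermediate
15 | potassium α-sulfonyl carbanion of 14 (not isolated) | C[C@H](CO[Si](C)(C)C(C)(C)C)[CH-]S(=O)(=O)C1=NN=NN1c1ccccc1.[K+] | intermediate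
16 | methyl (4Z,6E,8S)-9-[(tert-butyldimethylsilyl)oxy]-4,8-dimethylnona-4,6-dienoate | C[C@H](CO[Si](C)(C)C(C)(C)C)/C=C/C=C(/C)CCC(=O)OC | intermediate
17 | methyl 3-[(3S,6R)-6-{(2R)-1-[(tert-butyldimethylsilyl)oxy]propan-2-yl}-3-methyl-3,6-dihydro-1,2-dioxin-3-yl]propanoate | C[C@H](CO[Si](C)(C)C(C)(C)C)[C@H]1C=C[C@](C)(CCC(=O)OC)OO1 | intermediate
18 | methyl 3-[(3R,6R)-6-{(2R)-1-[(tert-butyldimethylsilyl)oxy]propan-2-yl}-3-methyl-1,2-dioxan-3-yl]propanoate | C[C@H](CO[Si](C)(C)C(C)(C)C)[C@H]1CC[C@](C)(CCC(=O)OC)OO1 | intermediate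
19 | 3-[(3R,6R)-6-{(2R)-1-[(tert-butyldimethylsilyl)oxy]propan-2-yl}-3-methyl-1,2-dioxan-3-yl]propanoic acid | C[C@H](CO[Si](C)(C)C(C)(C)C)[C@H]1CC[C@](C)(CCC(=O)O)OO1 | intermediate
20 | 6-methoxy-1-tetralone, 6-methoxy-3,4-dihydronaphthalen-1(2H)-one | COc1ccc2C(=O)CCCc2c1 | starting material
21 | dichloro(methyl)titanium 6-methoxy-1-methyl-1,2,3,4-tetrahydronaphthalen-1-olate (not isolated) | COc1ccc2c(c1)CCCC2(C)O[Ti](C)(Cl)Cl | intermediate
22 | 6-methoxy-1,1-dimethyl-1,2,3,4-tetrahydronaphthalene | COc1ccc2c(c1)CCCC2(C)C | intermediate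
23 | 6-methoxy-1,1-dimethyl-1,2,3,4,5,8-hexahydronaphthalene | COC1=CCC2=C(C1)CCCC2(C)C | intermediate
24 | 5,5-dimethyl-3,4,5,6,7,8-hexahydronaphthalen-2(1H)-one | O=C1CCC2=C(C1)CCCC2(C)C | intermediate
25 | potassium 5,5-dimethyl-3,4,5,6,7,8-hexahydronaphthalen-2-olate (not isolated) | [K+].[O-]C1=CC2=C(CC1)C(C)(C)CCC2 | intermediate
26 | 5,5-dimethyl-3,4,5,6,7,8-hexahydronaphthalen-2-yl trifluoromethanesulfonate | CC1(C)CCCC2=C1CCC(OS(=O)(=O)C(F)(F)F)=C2 | intermediate
27 | (5,5-dimethyl-3,4,5,6,7,8-hexahydronaphthalen-2-yl)trimethylstannane | CC1(C)CCCC2=C1CCC([Sn](C)(C)C)=C2 | intermediate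
28 | 3-[(3R,6R)-6-{(2R)-1-[(tert-butyldimethylsilyl)oxy]propan-2-yl}-3-methyl-1,2-dioxan-3-yl]propanoyl chloride (not isolated) | C[C@H](CO[Si](C)(C)C(C)(C)C)[C@H]1CC[C@](C)(CCC(=O)Cl)OO1 | intermediate
29 | 1-(5,5-dimethyl-3,4,5,6,7,8-hexahydronaphthalen-2-yl)-3-[(3R,6R)-6-{(2R)-1-[(tert-butyldimethylsilyl)oxy]propan-2-yl}-3-methyl-1,2-dioxan-3-yl]propan-1-one | C[C@H](CO[Si](C)(C)C(C)(C)C)[C@H]1CC[C@](C)(CCC(=O)C2=CC3=C(CC2)C(C)(C)CCC3)OO1 | intermediate
30 | 4-methylbenzenesulfonohydrazone of 29 (C=N geometry not defined) | C[C@H](CO[Si](C)(C)C(C)(C)C)[C@H]1CC[C@](C)(CCC(=NNS(=O)(=O)c2ccc(C)cc2)C2=CC3=C(CC2)C(C)(C)CCC3)OO1 | intermediate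
31 | N-(1,3,2-benzodioxaborol-2-yl)-N′-tosyl hydrazine from C=N hydroboration of 30, C9 epimers (not isolated) | C[C@H](CO[Si](C)(C)C(C)(C)C)[C@H]1CC[C@](C)(CCC(N(NS(=O)(=O)c2ccc(C)cc2)B2Oc3ccccc3O2)C2=CC3=C(CC2)C(C)(C)CCC3)OO1 | intermediate
32 | allylic monoalkyl diazene at C9, C9 epimers (not isolated) | C[C@H](CO[Si](C)(C)C(C)(C)C)[C@H]1CC[C@](C)(CCC(N=N)C2=CC3=C(CC2)C(C)(C)CCC3)OO1 | intermediate
33 | tert-butyl{[(2R)-2-{(3R,6S)-6-[(3Z)-3-(5,5-dimethyl-3,4,5,6,7,8-hexahydronaphthalen-2(1H)-ylidene)propyl]-6-methyl-1,2-dioxan-3-yl}propyl]oxy}dimethylsilane | C[C@H](CO[Si](C)(C)C(C)(C)C)[C@H]1CC[C@](C)(CC/C=C2/CCC3=C(CCCC3(C)C)C2)OO1 | intermediate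
34 | (2R)-2-{(3R,6S)-6-[(3Z)-3-(5,5-dimethyl-3,4,5,6,7,8-hexahydronaphthalen-2(1H)-ylidene)propyl]-6-methyl-1,2-dioxan-3-yl}propan-1-ol | C[C@H](CO)[C@H]1CC[C@](C)(CC/C=C2/CCC3=C(CCCC3(C)C)C2)OO1 | intermediate
35 | (2S)-2-{(3R,6S)-6-[(3Z)-3-(5,5-dimethyl-3,4,5,6,7,8-hexahydronaphthalen-2(1H)-ylidene)propyl]-6-methyl-1,2-dioxan-3-yl}propanal (not isolated) | C[C@H](C=O)[C@H]1CC[C@](C)(CC/C=C2/CCC3=C(CCCC3(C)C)C2)OO1 | intermediate
36 | (2S)-2-{(3R,6S)-6-[(3Z)-3-(5,5-dimethyl-3,4,5,6,7,8-hexahydronaphthalen-2(1H)-ylidene)propyl]-6-methyl-1,2-dioxan-3-yl}propanoic acid (CNP0223199.1) | C[C@H](C(=O)O)[C@H]1CC[C@](C)(CC/C=C2/CCC3=C(CCCC3(C)C)C2)OO1 | target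

## Step count

Total steps: 24.
Longest linear sequence: 15 steps (steps 1–6, 11–14, 20–24, from neryl acetate).

## The three steps most likely to fail

**Step 12 (singlet-oxygen cycloaddition).** Three things may go wrong:
- The inside C7 methylene raises the energy of the s-cis conformer, so ene and [2+2] reactions at the trisubstituted alkene may outrun the cycloaddition.
- A reversible perepoxide may isomerise the Z terminus before ring closure, which would erode the cis relationship of C3 and C6.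
- Facial discrimination by the C2 stereocentre may be weak.

Fallback, a stepwise closure of ring A that sets out from alcohol 11 and returns at 18:
- Alcohol 11 is oxidised (PhI(OAc)2, TEMPO, CH2Cl2) to (2R)-3-[(tert-butyldimethylsilyl)oxy]-2-methylpropanal F1.
- Reagent-controlled Brown allylation, with the enantiomer of B-allyldiisopinocampheylborane that gives the 2,3-anti carbinol, should give (2R,3S)-1-[(tert-butyldimethylsilyl)oxy]-2-methylhex-5-en-3-ol F2.
- Mesylation (MsCl, Et3N, CH2Cl2, 0 °C) gives (2R,3S)-1-[(tert-butyldimethylsilyl)oxy]-2-methylhex-5-en-3-yl methanesulfonate F3.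
- Cross-metathesis with methyl 4-methylpent-4-enoate (second-generation Hoveyda–Grubbs catalyst, CH2Cl2, 40 °C) gives methyl (7S,8R)-9-[(tert-butyldimethylsilyl)oxy]-4,8-dimethyl-7-[(methylsulfonyl)oxy]non-4-enoate F4, whose alkene geometry does not matter.
- Mukaiyama–Isayama hydroperoxysilylation (Co(acac)2, O2, Et3SiH, ClCH2CH2Cl, rt) puts the peroxide on the tertiary carbon and gives methyl (7S,8R)-9-[(tert-butyldimethylsilyl)oxy]-4,8-dimethyl-7-[(methylsulfonyl)oxy]-4-[(triethylsilyl)peroxy]nonanoate F5 as a mixture of epimers at that carbon.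
- K2CO3 in MeOH at 0 °C frees methyl (7S,8R)-9-[(tert-butyldimethylsilyl)oxy]-4-hydroperoxy-4,8-dimethyl-7-[(methylsulfonyl)oxy]nonanoate F6.
- Cs2CO3 in DMF closes ring A by 6-exo-tet displacement of the mesylate with inversion at C3, giving 18 together with methyl 3-[(3S,6R)-6-{(2R)-1-[(tert-butyldimethylsilyl)oxy]propan-2-yl}-3-methyl-1,2-dioxan-3-yl]propanoate F7, which is removed by chromatography.

This fixes C3 relative to C2 but leaves C6 to separation.

**Step 22 (tosylhydrazone reduction with transposition).** The borane or the warm elimination stage may attack the O–O bond, the hydrazone may be reduced incompletely, and the retro-ene may not discriminate well between the two alkene geometries.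

Fallback, which reaches the same diazene without borane or heating, sets out from dienone 29 and returns at 33:
- Luche reduction (NaBH4, CeCl3·7H2O, MeOH, −40 °C) gives 1-(5,5-dimethyl-3,4,5,6,7,8-hexahydronaphthalen-2-yl)-3-[(3S,6R)-6-{(2R)-1-[(tert-butyldimethylsilyl)oxy]propan-2-yl}-3-methyl-1,2-dioxan-3-yl]propan-1-ol F8 as a mixture of C9 epimers.
- Mitsunobu reaction with 2-nitrobenzenesulfonohydrazide (PPh3, DEAD, N-methylmorpholine, −30 °C) gives N-{1-(5,5-dimethyl-3,4,5,6,7,8-hexahydronaphthalen-2-yl)-3-[(3S,6R)-6-{(2R)-1-[(tert-butyldimethylsilyl)oxy]propan-2-yl}-3-methyl-1,2-dioxan-3-yl]propyl}-2-nitrobenzenesulfonohydrazide F9.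
- On warming to room temperature F9 loses the sulfinic acid to give diazene 32 and then 33.

Should the geometric preference itself be inadequate, the olefination described under step 20 supplies both isomers for separation.

**Step 20 (Stille acylation beside the peroxide).** Zerovalent palladium or the phosphine may insert into or reduce the O–O bond, the acylpalladium species may decarbonylate, and the dienylstannane may protodestannylate or aromatise.

Fallback, a direct olefination that bypasses the acylation and the transposition, sets out from ester 18 and ketone 24 and returns at 33: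
- Ester 18 is reduced (DIBAL-H, CH2Cl2, −78 °C) to 3-[(3R,6R)-6-{(2R)-1-[(tert-butyldimethylsilyl)oxy]propan-2-yl}-3-methyl-1,2-dioxan-3-yl]propanal F10.
- Ketone 24 is reduced (NaBH4, MeOH, 0 °C) to 5,5-dimethyl-1,2,3,4,5,6,7,8-octahydronaphthalen-2-ol F11.
- Mitsunobu reaction with 1-phenyl-1H-tetrazole-5-thiol (PPh3, DIAD, THF) gives 5-[(5,5-dimethyl-1,2,3,4,5,6,7,8-octahydronaphthalen-2-yl)sulfanyl]-1-phenyl-1H-tetrazole F12.
- Sulfur-selective oxidation ((NH4)6Mo7O24·4H2O, H2O2, EtOH, 0 °C) gives 5-[(5,5-dimethyl-1,2,3,4,5,6,7,8-octahydronaphthalen-2-yl)sulfonyl]-1-phenyl-1H-tetrazole F13.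
- Julia–Kocienski olefination of F10 with metallated F13 (LiN(SiMe3)2, THF, −78 °C → rt) forms C9=C2′ directly and should give 33 together with its geometric isomer, tert-butyl{[(2R)-2-{(3R,6S)-6-[(3E)-3-(5,5-dimethyl-3,4,5,6,7,8-hexahydronaphthalen-2(1H)-ylidene)propyl]-6-methyl-1,2-dioxan-3-yl}propyl]oxy}dimethylsilane F14, which is separated on silver-nitrate-impregnated silica.

Geometric control is given up in exchange for chemistry that uses no palladium, tin or borane.

## Further compounds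

F1 | step 12 | (2R)-3-[(tert-butyldimethylsilyl)oxy]-2-methylpropanal | C[C@H](CO[Si](C)(C)C(C)(C)C)C=O
F2 | step 12 | (2R,3S)-1-[(tert-butyldimethylsilyl)oxy]-2-methylhex-5-en-3-ol | C[C@H](CO[Si](C)(C)C(C)(C)C)[C@@H](O)CC=C
F3 | step 12 | (2R,3S)-1-[(tert-butyldimethylsilyl)oxy]-2-methylhex-5-en-3-yl methanesulfonate | C[C@H](CO[Si](C)(C)C(C)(C)C)[C@@H](OS(C)(=O)=O)CC=C
F4 | step 12 | methyl (7S,8R)-9-[(tert-butyldimethylsilyl)oxy]-4,8-dimethyl-7-[(methylsulfonyl)oxy]non-4-enoate (E/Z mixture) | C[C@H](CO[Si](C)(C)C(C)(C)C)[C@@H](OS(C)(=O)=O)CC=C(C)CCC(=O)OC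
F5 | step 12 | methyl (7S,8R)-9-[(tert-butyldimethylsilyl)oxy]-4,8-dimethyl-7-[(methylsulfonyl)oxy]-4-[(triethylsilyl)peroxy]nonanoate (C4 epimers) | C[C@H](CO[Si](C)(C)C(C)(C)C)[C@@H](OS(C)(=O)=O)CCC(C)(OO[Si](CC)(CC)CC)CCC(=O)OC
F6 | step 12 | methyl (7S,8R)-9-[(tert-butyldimethylsilyl)oxy]-4-hydroperoxy-4,8-dimethyl-7-[(methylsulfonyl)oxy]nonanoate (C4 epimers) | C[C@H](CO[Si](C)(C)C(C)(C)C)[C@@H](OS(C)(=O)=O)CCC(C)(OO)CCC(=O)OC
F7 | step 12 | methyl 3-[(3S,6R)-6-{(2R)-1-[(tert-butyldimethylsilyl)oxy]propan-2-yl}-3-methyl-1,2-dioxan-3-yl]propanoate (trans epimer of 18) | C[C@H](CO[Si](C)(C)C(C)(C)C)[C@H]1CC[C@@](C)(CCC(=O)OC)OO1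
F8 | step 22 | 1-(5,5-dimethyl-3,4,5,6,7,8-hexahydronaphthalen-2-yl)-3-[(3S,6R)-6-{(2R)-1-[(tert-butyldimethylsilyl)oxy]propan-2-yl}-3-methyl-1,2-dioxan-3-yl]propan-1-ol (C9 epimers) | C[C@H](CO[Si](C)(C)C(C)(C)C)[C@H]1CC[C@](C)(CCC(O)C2=CC3=C(CC2)C(C)(C)CCC3)OO1
F9 | step 22 | N-{1-(5,5-dimethyl-3,4,5,6,7,8-hexahydronaphthalen-2-yl)-3-[(3S,6R)-6-{(2R)-1-[(tert-butyldimethylsilyl)oxy]propan-2-yl}-3-methyl-1,2-dioxan-3-yl]propyl}-2-nitrobenzenesulfonohydrazide (C9 epimers) | C[C@H](CO[Si](C)(C)C(C)(C)C)[C@H]1CC[C@](C)(CCC(N(N)S(=O)(=O)c2ccccc2[N+](=O)[O-])C2=CC3=C(CC2)C(C)(C)CCC3)OO1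
F10 | step 20 | 3-[(3R,6R)-6-{(2R)-1-[(tert-butyldimethylsilyl)oxy]propan-2-yl}-3-methyl-1,2-dioxan-3-yl]propanal | C[C@H](CO[Si](C)(C)C(C)(C)C)[C@H]1CC[C@](C)(CCC=O)OO1
F11 | step 20 | 5,5-dimethyl-1,2,3,4,5,6,7,8-octahydronaphthalen-2-ol (racemic) | OC1CCC2=C(C1)CCCC2(C)C
F12 | step 20 | 5-[(5,5-dimethyl-1,2,3,4,5,6,7,8-octahydronaphthalen-2-yl)sulfanyl]-1-phenyl-1H-tetrazole (racemic) | CC1(C)CCCC2=C1CCC(C2)SC1=NN=NN1c1ccccc1
F13 | step 20 | 5-[(5,5-dimethyl-1,2,3,4,5,6,7,8-octahydronaphthalen-2-yl)sulfonyl]-1-phenyl-1H-tetrazole (racemic) | CC1(C)CCCC2=C1CCC(C2)S(=O)(=O)C1=NN=NN1c1ccccc1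
F14 | step 20 | tert-butyl{[(2R)-2-{(3R,6S)-6-[(3E)-3-(5,5-dimethyl-3,4,5,6,7,8-hexahydronaphthalen-2(1H)-ylidene)propyl]-6-methyl-1,2-dioxan-3-yl}propyl]oxy}dimethylsilane | C[C@H](CO[Si](C)(C)C(C)(C)C)[C@H]1CC[C@](C)(CC/C=C2\CCC3=C(CCCC3(C)C)C2)OO1
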